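Reagent is conserved in the count: however it reacts, a flask cannot use more than was charged. That is how I left these five flasks for whoever took over the bench.

| flask | starting material | reagent | remark | time |
|---|---|---|---|---|
| dawn | 0.13 M | 0.066 M | run made earlier |  |
| autumn | 0.13 M | 0.50 M | run made earlier |  |
| dusk | 0.16 M | 0.13 M | run made earlier |  |
| theta | 0.080 M | 0.250 M |  | 15 h |
| delta | 0.13 M | 0.0600 M |  | 15 h |
| epsilon | 0.40 M | 0.400 M |  | 15 h |
| beta | 0.13 M | 0.130 M |  | 15 h |
| gamma | 0.40 M | 0.0600 M |  | 15 h |

| run | time / h | target / % |
|---|---|---|
| dawn | 0.500 | 39.6 |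
| dawn | 1.33 | 42.3 |
| dawn | 2.50 | 40.4 |
| dawn | 4.00 | 38.8 |
| dawn | 6.00 | 36.1 |
| dawn | 8.00 | 34.6 |
| autumn | 0.667 | 88.6 |
| autumn | 1.00 | 86.8 |
| autumn | 1.50 | 83.8 |
| autumn | 2.50 | 79.2 |
| autumn | 5.00 | 73.6 |
| autumn | 8.00 | 69.1 |
| dusk | 0.667 | 63.0 |
| dusk | 1.00 | 65.0 |
| dusk | 2.00 | 63.6 |
| dusk | 4.00 | 57.9 |
| dusk | 8.00 | 53.7 |

(scatter of a reading: 0.5 percentage points)



1. the flasks by amount of target, in percent of the starting material charged, highest first, at 15 h (theta / delta / epsilon / beta / gamma)
2. the same order at 5.0 d (theta / delta / epsilon / beta / gamma)
3. the amount of target, in percent of the starting material charged of the flask you put first, at 15 h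
4. the amount of target, in percent of the starting material charged of the flask you put last, at 15 h

For gamma, the reagent charged as a fraction of the starting material charged, which I called the cover 15.0%, made reagent the limiting reagent. Delta's cover was 46.2%. Dawn, at cover 50.8%, last read 34.6%, and that reading gave a keep of 68.2% of the cover as target; dusk read 66.1% on the same reckoning. So I told my successor to expect about 10.2% of target in gamma at 15 h and 31.5% in delta. Theta was charged with more reagent than starting material, so I expected it to go as autumn did, and I put it below autumn's last reading of 69.1%, which was still falling. Beta and epsilon both had cover 100%, which could not part them. I asked that no reagent be added, since a top-up changes the cover.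

The forecast gave theta > epsilon > beta > delta > gamma at 15 h and theta > epsilon > beta > delta > gamma at 5.0 d, with 66% for theta and 10% for gamma, reasoning that the target “relaxes towards a plateau rather than decaying away”.

The flasks gave theta > epsilon > beta > delta > gamma at 15 h and theta > epsilon > beta > delta > gamma at 5.0 d, with 64.7% for theta and 10.2% for gamma.

    target ⇌ isomer of the product (K = 0.460, k = 0.0930 h⁻¹)
    reagent + intermediate A → side product (k = 2.50 M⁻¹ h⁻¹)
    starting material + reagent ⇌ intermediate B (K = 4.70 M⁻¹, k = 2.20 M⁻¹ h⁻¹)
    starting material + reagent → target (k = 46.0 M⁻¹ h⁻¹)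
    starting material → intermediate A (k = 0.620 h⁻¹)

In gamma, target, isomer of the product and side product summed to 15.0% at 15.0 h, against a cover of 15.0%, while 85.0% sat as intermediate A. Holding the reagent level raised gamma's target from 10.2% to 56.3%, so the falling level of reagent was the main reason for its low figure. Theta's neighbour with 0.062 M of reagent had cover 77.5%; its three products summed to 72.5%, and 6.4% of its own reagent charge stood free.

The earlier runs and the new flask stem from a simulated flask on assumed constants.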